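A direct plan would buy ring A as 1,2,3,4-tetramethoxybenzene A1 and turn it by lithiation–borylation–oxidation and ortho-formylation into the salicylaldehyde A2.
It would then lithiate the enol ether A3 (from a Wittig methoxymethylenation of the silylated B-ring aldehyde) at its α-carbon, add it to A2, oxidise the carbinol to the α-methoxy enone A4, close ring C last with iodine/DMSO and desilylate.
Its weakest steps would be:
- the α-lithiation of the β-aryl enol ether and its addition to the phenoxide aldehyde, which has no close precedent, needs the E isomer of an unselective Wittig reaction (half the material lost) and competes with elimination to the arylalkyne;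
- the hot iodine/DMSO closure of ring C on the most advanced material, where HI can hydrolyse the enol ether, strip the silyl ethers or cleave the 5-O-methyl group;
- the four-operation run-up from A1 to A2 that only adds OH and CHO to a purchased benzene.

Plan of the new route (flavone numbering):
- Retrosynthesis: debenzylation and O-methylation, then ring A is cut at C4a–C5 and C8–C8a; ring C is cut at C2–C3 and O1–C8a.
- Ring order: ring B is bought, ring C (a γ-pyranone carrying ring B) is made first, ring A arises last by ring expansion of a squarate adduct.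
- Enabling feature: in ring A, C5 and C8 are para oxygen-bearing carbons flanking C6–OMe and C7–OMe, and the remaining bond C4a–C8a is the C5=C6 double bond of pyranone ring C.
- This is the hydroquinone that a 4-alkenyl-4-hydroxy-2,3-dimethoxycyclobutenone gives on heating, so dimethyl squarate supplies C5–C8 with all four oxygens at once.
- No enol ether is lithiated, no Wittig isomer is discarded, ring C is never closed oxidatively on late material, and the last two steps are a methylation and a hydrogenolysis.

Key step: step 5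

Assumption: lithiation of pyranone 11 is taken to occur at C6, the CH next to the ring oxygen; an adduct formed through C5 would give the same hydroquinone 17 in step 5, so the assignment does not change the outcome.

Step 1
Reactants: 1 methyl 3,5-dihydroxy-4-methoxybenzoate
Product: 3 3,5-bis(benzyloxy)-4-methoxybenzoic acid, via bis-benzyl ether methyl ester 2 (not isolated)
Conditions: BnBr (2.4 equiv), K2CO3, acetone, reflux; filter, evaporate; 2 M aq. NaOH, MeOH–THF, 60 °C; 1 M HCl
Reagents that add atoms: benzyl bromide, BrCc1ccccc1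
Why: Williamson O-benzylation of both phenols followed by saponification without isolation; benzyl ethers are chosen because they should survive the lithium amide, the acid chloride, the thermolysis and the methylation and come off by hydrogenolysis at the end.

Step 2
Reactants: 4 (Z)-1-bromo-2-ethoxyethene; 5 N,2-dimethoxy-N-methylacetamide
Product: 7 (Z)-4-ethoxy-1-methoxybut-3-en-2-one, via (Z)-2-ethoxyvinyllithium 6 (not isolated)
Conditions: 4, t-BuLi (2.0 equiv), Et2O, −78 °C; then 5, −78 → 0 °C; sat. NH4Cl
Reagents that add atoms: none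
Why: Bromine–lithium exchange with retention gives the cis-β-ethoxyvinyllithium, which acylates once on the Weinreb amide through the chelated tetrahedral adduct to give the β-ethoxy enone; the alkene geometry is of no consequence later.

Step 3
Reactants: 3 3,5-bis(benzyloxy)-4-methoxybenzoic acid; 7 (Z)-4-ethoxy-1-methoxybut-3-en-2-one
Product: 11 2-[3,5-bis(benzyloxy)-4-methoxyphenyl]-3-methoxy-4H-pyran-4-one, via acid chloride 8 (not isolated), via lithium enolate 9 (not isolated), via diketone 10 (not isolated)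
Conditions: 3, (COCl)2, cat. DMF, CH2Cl2, rt, evaporate; 7 (2.1 equiv), LiN(SiMe3)2 (2.1 equiv), THF, −78 °C; 8 in THF, −78 °C, 1 h; AcOH; crude in CH2Cl2, TFA (2 equiv), rt
Reagents that add atoms: none
Why: C-acylation of the lithium enolate of a β-alkoxy enone with an aroyl chloride (the second equivalent of enolate takes up the acidic diketone proton) followed by acid-catalysed 6-endo oxa-Michael addition–elimination of ethanol is the established γ-pyranone synthesis, and since the methoxymethyl group is the only enolisable position of 7 the methoxy group must end at C3 next to the aryl-bearing C2.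

Step 4
Reactants: 11 2-[3,5-bis(benzyloxy)-4-methoxyphenyl]-3-methoxy-4H-pyran-4-one; 12 dimethyl squarate (3,4-dimethoxycyclobut-3-ene-1,2-dione)
Product: 14 rac-4-{6-[3,5-bis(benzyloxy)-4-methoxyphenyl]-5-methoxy-4-oxo-4H-pyran-2-yl}-4-hydroxy-2,3-dimethoxycyclobut-2-en-1-one, via 6-lithiopyranone 13 (not isolated)
Conditions: lithium 2,2,6,6-tetramethylpiperidide (1.1 equiv, from 2,2,6,6-tetramethylpiperidine + n-BuLi), THF, −78 °C, 20 min; cannulated into 12 (1.5 equiv), THF, −78 °C; sat. NH4Cl at −78 °C
Reagents that add atoms: none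
Why: Lithium amides deprotonate vinylogous esters and amides of this kind (isoflavones at C2, uracils at C6) at the CH next to the ring heteroatom, here C6, where the carbanion has no β-leaving group, and like other alkenyl- and heteroaryllithiums it should add 1,2 to one carbonyl group of dimethyl squarate, which is far more electrophilic than the pyranone carbonyl; the hindered amide should not add to C6, the benzyl ethers should not be metalated at −78 °C, and the racemic carbinol centre disappears in step 5.

Step 5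
Reactants: 14 rac-4-{6-[3,5-bis(benzyloxy)-4-methoxyphenyl]-5-methoxy-4-oxo-4H-pyran-2-yl}-4-hydroxy-2,3-dimethoxycyclobut-2-en-1-one
Product: 17 2-[3,5-bis(benzyloxy)-4-methoxyphenyl]-5,8-dihydroxy-3,6,7-trimethoxy-4H-chromen-4-one, via dienylketene 15 (not isolated), via 4aH-chromenedione 16 (not isolated)
Conditions: degassed p-xylene (0.02 M), 138 °C, argon, 1–2 h; cooled under argon and used directly
Reagents that add atoms: none
Why: Thermal conrotatory 4π ring opening of the cyclobutenone between C1 and C4 should give the dienylketene 15, which closes by 6π-electrocyclisation of the ketene carbon onto pyranone C5 and tautomerises through loss of the doubly activated C4a–H of 16 to the hydroquinone; this is the Moore ring expansion of 4-alkenyl- and 4-heteroaryl-4-hydroxycyclobutenones, closely related to the benzannulation of chromone-derived cyclobutenones to xanthones. Ring A is thus closed in a 6π-electrocyclic mode, the new bond being C4a–C5, with C5–C8 and their four oxygens from the squarate and C4a and C8a from the pyranone. No stereocentre remains, since the carbinol carbon becomes aromatic C8 and the transient C4a centre of 16 is lost on enolisation. The selectivity needed is the torquoselectivity of the opening: the hydroxyl donor rotates outward, which places the pyranyl group cis to the ketene so that cyclisation should outrun lactonisation to a furanone. C5–H of the pyranone, the nucleophilic β-carbon of the ring enol ether, is the only position the ketene carbon can reach, so no regiochemical choice exists. The new 5-hydroxyl is hydrogen-bonded to the C4 carbonyl, which adds driving force, and exclusion of air protects the hydroquinone from oxidation to the 5,8-quinone.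

Step 6
Reactants: 17 2-[3,5-bis(benzyloxy)-4-methoxyphenyl]-5,8-dihydroxy-3,6,7-trimethoxy-4H-chromen-4-one
Product: 18 2-[3,5-bis(benzyloxy)-4-methoxyphenyl]-3,5,6,7,8-pentamethoxy-4H-chromen-4-one
Conditions: MeI (8 equiv), K2CO3 (6 equiv), DMF, 50 °C, argon
Reagents that add atoms: iodomethane, CI
Why: Williamson methylation of both hydroquinone hydroxyls, the chelated 5-OH being slower and driven by excess reagent and warming as in the permethylation of 5-hydroxyflavones, with argon keeping the hydroquinone dianion from oxidation.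

Step 7
Reactants: 18 2-[3,5-bis(benzyloxy)-4-methoxyphenyl]-3,5,6,7,8-pentamethoxy-4H-chromen-4-one
Product: 19 2-(3,5-dihydroxy-4-methoxyphenyl)-3,5,6,7,8-pentamethoxy-4H-chromen-4-one (3',5'-dihydroxy-3,5,6,7,8,4'-hexamethoxyflavone)
Conditions: H2 (1 atm), Pd/C (10 wt% palladium on carbon), EtOAc–MeOH (1:1), rt
Reagents that add atoms: none
Why: Hydrogenolysis of the two benzyl aryl ethers, under which the tetrasubstituted C2=C3 bond of the flavone and the six methyl ethers should be inert; the product is achiral.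

**Compound list**
1 | methyl 3,5-dihydroxy-4-methoxybenzoate | COC(=O)c1cc(O)c(OC)c(O)c1 | starting material
2 | methyl 3,5-bis(benzyloxy)-4-methoxybenzoate | COC(=O)c1cc(OCc2ccccc2)c(OC)c(OCc2ccccc2)c1 | intermediate (not isolated)
3 | 3,5-bis(benzyloxy)-4-methoxybenzoic acid | OC(=O)c1cc(OCc2ccccc2)c(OC)c(OCc2ccccc2)c1 | intermediate
4 | (Z)-1-bromo-2-ethoxyethene | CCO/C=C\Br | starting material
5 | N,2-dimethoxy-N-methylacetamide | COCC(=O)N(C)OC | starting material
6 | (Z)-2-ethoxyvinyllithium | CCO/C=C\[Li] | intermediate (not isolated)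
7 | (Z)-4-ethoxy-1-methoxybut-3-en-2-one | CCO/C=C\C(=O)COC | intermediate
8 | 3,5-bis(benzyloxy)-4-methoxybenzoyl chloride | ClC(=O)c1cc(OCc2ccccc2)c(OC)c(OCc2ccccc2)c1 | intermediate (not isolated)
9 | lithium (1Z,3Z)-4-ethoxy-1-methoxybuta-1,3-dien-2-olate | CO/C=C(\O[Li])/C=C\OCC | intermediate (not isolated)
10 | (4Z)-1-[3,5-bis(benzyloxy)-4-methoxyphenyl]-5-ethoxy-2-methoxypent-4-ene-1,3-dione (racemic at C2, largely enolised) | CCO/C=C\C(=O)C(OC)C(=O)c1cc(OCc2ccccc2)c(OC)c(OCc2ccccc2)c1 | intermediate (not isolated)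
11 | 2-[3,5-bis(benzyloxy)-4-methoxyphenyl]-3-methoxy-4H-pyran-4-one | COc1c(-c2cc(OCc3ccccc3)c(OC)c(OCc3ccccc3)c2)occc1=O | intermediate
12 | dimethyl squarate (3,4-dimethoxycyclobut-3-ene-1,2-dione) | COC1=C(OC)C(=O)C1=O | starting material
13 | {6-[3,5-bis(benzyloxy)-4-methoxyphenyl]-5-methoxy-4-oxo-4H-pyran-2-yl}lithium | COc1c(-c2cc(OCc3ccccc3)c(OC)c(OCc3ccccc3)c2)oc([Li])cc1=O | intermediate (not isolated)
14 | rac-4-{6-[3,5-bis(benzyloxy)-4-methoxyphenyl]-5-methoxy-4-oxo-4H-pyran-2-yl}-4-hydroxy-2,3-dimethoxycyclobut-2-en-1-one (carbinol centre racemic) | COC1=C(OC)C(O)(c2cc(=O)c(OC)c(-c3cc(OCc4ccccc4)c(OC)c(OCc4ccccc4)c3)o2)C1=O | intermediate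
15 | (3Z)-4-{6-[3,5-bis(benzyloxy)-4-methoxyphenyl]-5-methoxy-4-oxo-4H-pyran-2-yl}-4-hydroxy-2,3-dimethoxybuta-1,3-dien-1-one (ketene cis to the pyranyl group) | O=C=C(OC)/C(OC)=C(O)\c1cc(=O)c(OC)c(-c2cc(OCc3ccccc3)c(OC)c(OCc3ccccc3)c2)o1 | intermediate (not isolated)
16 | 2-[3,5-bis(benzyloxy)-4-methoxyphenyl]-8-hydroxy-3,6,7-trimethoxy-4aH-chromene-4,5-dione (C4a racemic, transient) | COC1=C(OC)C(O)=C2OC(-c3cc(OCc4ccccc4)c(OC)c(OCc4ccccc4)c3)=C(OC)C(=O)C2C1=O | intermediate (not isolated)
17 | 2-[3,5-bis(benzyloxy)-4-methoxyphenyl]-5,8-dihydroxy-3,6,7-trimethoxy-4H-chromen-4-one | COc1c(OC)c(O)c2oc(-c3cc(OCc4ccccc4)c(OC)c(OCc4ccccc4)c3)c(OC)c(=O)c2c1O | intermediate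
18 | 2-[3,5-bis(benzyloxy)-4-methoxyphenyl]-3,5,6,7,8-pentamethoxy-4H-chromen-4-one | COc1c(OC)c(OC)c2oc(-c3cc(OCc4ccccc4)c(OC)c(OCc4ccccc4)c3)c(OC)c(=O)c2c1OC | intermediate
19 | 2-(3,5-dihydroxy-4-methoxyphenyl)-3,5,6,7,8-pentamethoxy-4H-chromen-4-one | COc1c(O)cc(-c2oc3c(OC)c(OC)c(OC)c(OC)c3c(=O)c2OC)cc1O | target

Total step count: 7. Longest linear sequence: 6 steps (steps 1, 3, 4, 5, 6, 7); step 2 is a one-step side branch.

The three steps most likely to fail:

Step 4. The lithiated pyranone may add to C6 or to the carbonyl group of pyranone that is not yet deprotonated, or lithiation at C5 may be followed by β-elimination with opening of ring C. The fallback sets out from 11 and comes back at 14, and makes the carbanion by halogen–metal exchange instead of deprotonation. Pyranone 11 would be zincated at C6 with TMPZnCl·LiCl (THF, 25 °C), a base that tolerates the pyranone carbonyl, to give {6-[3,5-bis(benzyloxy)-4-methoxyphenyl]-5-methoxy-4-oxo-4H-pyran-2-yl}zinc chloride F1. Iodinolysis with I2 should give 2-[3,5-bis(benzyloxy)-4-methoxyphenyl]-6-iodo-3-methoxy-4H-pyran-4-one F2, which is isolated. Iodine–magnesium exchange with iPrMgCl·LiCl (THF, −78 °C) would then give {6-[3,5-bis(benzyloxy)-4-methoxyphenyl]-5-methoxy-4-oxo-4H-pyran-2-yl}magnesium chloride F3, a softer carbanion formed with no amide base and no unmetalated pyranone present. Added to 12 at −78 °C, it should give 14.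

Step 5. Inward rotation of the hydroxyl at ring opening would let it trap the ketene as a furanone, closure onto the electron-poor pyranone double bond may be slow, and the hydroquinone may oxidise in air to the 5,8-quinone. The fallback sets out from 14 and comes back at 18, bypassing 17. The tertiary carbinol would be methylated with MeI/Ag2O (K2CO3, MeCN, rt) to rac-4-{6-[3,5-bis(benzyloxy)-4-methoxyphenyl]-5-methoxy-4-oxo-4H-pyran-2-yl}-2,3,4-trimethoxycyclobut-2-en-1-one F4. Its thermolysis (p-xylene, 138 °C) cannot lactonise and should pass through (3Z)-4-{6-[3,5-bis(benzyloxy)-4-methoxyphenyl]-5-methoxy-4-oxo-4H-pyran-2-yl}-2,3,4-trimethoxybuta-1,3-dien-1-one F5 and 2-[3,5-bis(benzyloxy)-4-methoxyphenyl]-3,6,7,8-tetramethoxy-4aH-chromene-4,5-dione F6. The product would be the air-stable 2-[3,5-bis(benzyloxy)-4-methoxyphenyl]-5-hydroxy-3,6,7,8-tetramethoxy-4H-chromen-4-one F7, which is methylated (MeI, K2CO3, DMF, 50 °C) to 18.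

Step 3. O-acylation of the α-methoxy enolate in place of C-acylation, or condensation of the enolate with its own enone, would leave too little diketone for the cyclisation. The fallback sets out from 7 and comes back at 10, and forms the C2–C3 bond by an aldol addition, in which O-acylation cannot occur. Commercial 3,5-dihydroxy-4-methoxybenzaldehyde F8 would be benzylated (BnBr, K2CO3, acetone) to 3,5-bis(benzyloxy)-4-methoxybenzaldehyde F9. Addition of enolate 9 (from 7 and LiN(SiMe3)2, THF, −78 °C) should give (4Z)-1-[3,5-bis(benzyloxy)-4-methoxyphenyl]-5-ethoxy-1-hydroxy-2-methoxypent-4-en-3-one F10 as a mixture of racemic diastereomers. Dess–Martin oxidation (CH2Cl2, NaHCO3, rt) should give 10, which is cyclised with TFA as in step 3.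

**Further compounds**
F1 | step 4 | {6-[3,5-bis(benzyloxy)-4-methoxyphenyl]-5-methoxy-4-oxo-4H-pyran-2-yl}zinc chloride | COc1c(-c2cc(OCc3ccccc3)c(OC)c(OCc3ccccc3)c2)oc([Zn]Cl)cc1=O
F2 | step 4 | 2-[3,5-bis(benzyloxy)-4-methoxyphenyl]-6-iodo-3-methoxy-4H-pyran-4-one | COc1c(-c2cc(OCc3ccccc3)c(OC)c(OCc3ccccc3)c2)oc(I)cc1=O
F3 | step 4 | {6-[3,5-bis(benzyloxy)-4-methoxyphenyl]-5-methoxy-4-oxo-4H-pyran-2-yl}magnesium chloride | COc1c(-c2cc(OCc3ccccc3)c(OC)c(OCc3ccccc3)c2)oc([Mg]Cl)cc1=O
F4 | step 5 | rac-4-{6-[3,5-bis(benzyloxy)-4-methoxyphenyl]-5-methoxy-4-oxo-4H-pyran-2-yl}-2,3,4-trimethoxycyclobut-2-en-1-one | COC1=C(OC)C(OC)(c2cc(=O)c(OC)c(-c3cc(OCc4ccccc4)c(OC)c(OCc4ccccc4)c3)o2)C1=O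
F5 | step 5 | (3Z)-4-{6-[3,5-bis(benzyloxy)-4-methoxyphenyl]-5-methoxy-4-oxo-4H-pyran-2-yl}-2,3,4-trimethoxybuta-1,3-dien-1-one | O=C=C(OC)/C(OC)=C(OC)\c1cc(=O)c(OC)c(-c2cc(OCc3ccccc3)c(OC)c(OCc3ccccc3)c2)o1
F6 | step 5 | 2-[3,5-bis(benzyloxy)-4-methoxyphenyl]-3,6,7,8-tetramethoxy-4aH-chromene-4,5-dione (C4a racemic, transient) | COC1=C(OC)C(OC)=C2OC(-c3cc(OCc4ccccc4)c(OC)c(OCc4ccccc4)c3)=C(OC)C(=O)C2C1=O
F7 | step 5 | 2-[3,5-bis(benzyloxy)-4-methoxyphenyl]-5-hydroxy-3,6,7,8-tetramethoxy-4H-chromen-4-one | COc1c(OC)c(OC)c2oc(-c3cc(OCc4ccccc4)c(OC)c(OCc4ccccc4)c3)c(OC)c(=O)c2c1O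
F8 | step 3 | 3,5-dihydroxy-4-methoxybenzaldehyde | COc1c(O)cc(C=O)cc1O
F9 | step 3 | 3,5-bis(benzyloxy)-4-methoxybenzaldehyde | COc1c(OCc2ccccc2)cc(C=O)cc1OCc1ccccc1
F10 | step 3 | (4Z)-1-[3,5-bis(benzyloxy)-4-methoxyphenyl]-5-ethoxy-1-hydroxy-2-methoxypent-4-en-3-one (racemic diastereomer mixture) | CCO/C=C\C(=O)C(OC)C(O)c1cc(OCc2ccccc2)c(OC)c(OCc2ccccc2)c1
A1 | direct plan | 1,2,3,4-tetramethoxybenzene | COc1ccc(OC)c(OC)c1OC
A2 | direct plan | 2-hydroxy-3,4,5,6-tetramethoxybenzaldehyde | O=Cc1c(O)c(OC)c(OC)c(OC)c1OC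
A3 | direct plan | (E)-2-methoxy-5-(2-methoxyethenyl)-1,3-bis[(triisopropylsilyl)oxy]benzene | CO/C=C/c1cc(O[Si](C(C)C)(C(C)C)C(C)C)c(OC)c(O[Si](C(C)C)(C(C)C)C(C)C)c1
A4 | direct plan | (E)-1-(2-hydroxy-3,4,5,6-tetramethoxyphenyl)-2-methoxy-3-{4-methoxy-3,5-bis[(triisopropylsilyl)oxy]phenyl}prop-2-en-1-one | CO/C(=C/c1cc(O[Si](C(C)C)(C(C)C)C(C)C)c(OC)c(O[Si](C(C)C)(C(C)C)C(C)C)c1)C(=O)c1c(O)c(OC)c(OC)c(OC)c1OC
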